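Ring A (C4a–C5–C6–C7–C8–C8a) is a resorcinol carrying oxygen on C8a and C7 and hydrogen on C8, the signature of a vinylketene–ynol ether benzannulation, so it is assembled last from an open chain. An unsaturated acid chloride that already holds the C4 stereocentre in a 3-arylglutarate half-ester arm is dehydrochlorinated to a vinylketene, which takes up tert-butoxyacetylene; cyclobutenone opening and 6π closure forge C8a–C8, C7–C6 and C8a–C4a, and the new C8a phenol, ortho to the C4 arm, closes O1–C2 onto the methyl ester. C4 is set earlier by desymmetrising methanolysis of the arylglutaric anhydride and is never disturbed.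

Key step: step 11

Remarks on the chemistry
- Configuration: the C4 centre keeps one spatial arrangement from the half-ester to the target. Its descriptor is R throughout, except in the transient ketene, cyclobutenone, dienylketene and dienone of the key step, where it reads S only because the CIP ranking of its neighbours changes.
- Assumption: the quinine-derived catalyst of step 3 is taken to give the (R)-half-ester. If the configuration check on the half-ester shows the opposite sense, the quinidine-derived pseudoenantiomer is used with no other change.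
- Key-step partners: the alkene geometry of the acid chloride is erased on ketene formation, so E/Z mixtures are usable. tert-Butyl ynol ethers lose isobutene on warming, so the alkyne is made fresh (step 10), the cycloaddition is run cold, and heat is applied only after the excess alkyne has been removed.

Step 1
Reactants: 1 3,4-bis(benzyloxy)benzaldehyde; 2 ethyl acetoacetate (2.2 equiv)
Product: 4 3-[3,4-bis(benzyloxy)phenyl]pentanedioic acid, via bis(acetoacetate) adduct 3 (not isolated)
Conditions: piperidine (cat.), EtOH, 20 °C; then aq. KOH, reflux; then HCl to pH 1, 0 °C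
Reagents that add atoms: potassium hydroxide, [K+].[OH-]
Why: Knoevenagel condensation and Michael addition of a second acetoacetate give the 2:1 adduct, which hot alkali degrades by double retro-Claisen deacetylation and saponification to the 3-arylglutaric acid, with the benzyl ethers inert to base.

Step 2
Reactants: 4 3-[3,4-bis(benzyloxy)phenyl]pentanedioic acid
Product: 5 4-[3,4-bis(benzyloxy)phenyl]oxane-2,6-dione
Conditions: Ac2O, 100 °C; crystallise
Reagents that add atoms: none
Why: Cyclodehydration of a 1,5-diacid with acetic anhydride gives the six-membered cyclic anhydride, which should crystallise free of diacid.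

Step 3
Reactants: 5 4-[3,4-bis(benzyloxy)phenyl]oxane-2,6-dione
Product: 6 (R)-3-[3,4-bis(benzyloxy)phenyl]-5-methoxy-5-oxopentanoic acid
Conditions: MeOH (10 equiv), 9-amino(9-deoxy)epi-quinine 3,5-bis(trifluoromethyl)benzenesulfonamide (10 mol%), MTBE (0.05 M), 20 °C; acid wash; recrystallise; check configuration and ee
Reagents that add atoms: methanol, CO
Why: In this desymmetrising alcoholysis the quinuclidine nitrogen activates methanol by general-base catalysis while the sulfonamide N–H binds one of the two enantiotopic carbonyl groups, so the stereocentre (later C4) is set by catalyst control.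

Step 4
Reactants: 6 (R)-3-[3,4-bis(benzyloxy)phenyl]-5-methoxy-5-oxopentanoic acid
Product: 7 methyl (R)-3-[3,4-bis(benzyloxy)phenyl]-5-hydroxypentanoate
Conditions: BH3·SMe2 (1.3 equiv), THF, −10 → 20 °C; MeOH quench; used crude
Reagents that add atoms: none
Why: Borane reduces a carboxylic acid through its acyloxyborane far faster than an ester, so only the acid arm is taken to the primary alcohol and the stereocentre, which carries no acidic hydrogen, is untouched.

Step 5
Reactants: 7 methyl (R)-3-[3,4-bis(benzyloxy)phenyl]-5-hydroxypentanoate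
Product: 8 methyl (R)-3-[3,4-bis(benzyloxy)phenyl]-5-oxopentanoate
Conditions: Dess–Martin periodinane (1.2 equiv), CH2Cl2, 0 → 20 °C
Reagents that add atoms: none
Why: Dess–Martin oxidation converts the primary alcohol into the aldehyde under mild conditions that leave the ester, the benzyl ethers and the β-stereocentre alone.

Step 6
Reactants: 9 tert-butyl diethylphosphonoacetate (1.3 equiv); 10 4-(2-bromoethyl)-1,2-dimethoxybenzene
Product: 11 tert-butyl 2-(diethoxyphosphoryl)-4-(3,4-dimethoxyphenyl)butanoate (racemic)
Conditions: NaH (1.05 equiv), NaI (cat.), DMF, 0 → 55 °C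
Reagents that add atoms: none
Why: SN2 C-alkylation of the stabilised phosphonoacetate carbanion with the primary bromide, where the soft, weakly basic anion favours substitution over E2 and the excess of 9 suppresses dialkylation.

Step 7
Reactants: 8 methyl (R)-3-[3,4-bis(benzyloxy)phenyl]-5-oxopentanoate; 11 tert-butyl 2-(diethoxyphosphoryl)-4-(3,4-dimethoxyphenyl)butanoate (1.2 equiv)
Product: 12 methyl (3R,5E)-3-[3,4-bis(benzyloxy)phenyl]-6-(tert-butoxycarbonyl)-8-(3,4-dimethoxyphenyl)oct-5-enoate
Conditions: NaH (1.15 equiv), THF, 0 °C; then 8, 0 → 20 °C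
Reagents that add atoms: none
Why: Horner–Wadsworth–Emmons olefination with the α-substituted phosphonate should give the trisubstituted enoate mainly as the E isomer, the stereocentre being β to the aldehyde and so not epimerisable, and any Z isomer can be carried on because the geometry is erased in step 11.

Step 8
Reactants: 12 methyl (3R,5E)-3-[3,4-bis(benzyloxy)phenyl]-6-(tert-butoxycarbonyl)-8-(3,4-dimethoxyphenyl)oct-5-enoate
Product: 13 (2E,5R)-5-[3,4-bis(benzyloxy)phenyl]-2-[2-(3,4-dimethoxyphenyl)ethyl]-7-methoxy-7-oxohept-2-enoic acid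
Conditions: TFA/CH2Cl2 (1:4), Et3SiH (2.5 equiv), 0 → 20 °C
Reagents that add atoms: none
Why: Acidolysis of the tert-butyl ester (alkyl–oxygen cleavage) spares the methyl ester and the benzyl aryl ethers, and triethylsilane reduces the tert-butyl cation to isobutane before it can alkylate the electron-rich rings.

Step 9
Reactants: 13 (2E,5R)-5-[3,4-bis(benzyloxy)phenyl]-2-[2-(3,4-dimethoxyphenyl)ethyl]-7-methoxy-7-oxohept-2-enoic acid
Product: 14 methyl (3R,5E)-3-[3,4-bis(benzyloxy)phenyl]-6-(chlorocarbonyl)-8-(3,4-dimethoxyphenyl)oct-5-enoate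
Conditions: (COCl)2 (1.5 equiv), DMF (cat.), CH2Cl2, 0 → 20 °C; evaporate, toluene azeotrope; used at once
Reagents that add atoms: oxalyl chloride, O=C(Cl)C(=O)Cl
Why: Vilsmeier-type activation converts the acid into the acid chloride with only gaseous by-products, so the sensitive product needs no purification.

Step 10
Reactants: 15 trichloroethylene
Product: 18 tert-butoxyacetylene, via dichlorovinyl ether 16 (not isolated), via lithium tert-butoxyacetylide 17 (not isolated)
Conditions: KOtBu (1.1 equiv), THF, −50 → 20 °C; then n-BuLi (2.3 equiv), −78 → −40 °C; then H2O, −40 → 0 °C; cold pentane extraction; titrated solution kept at −20 °C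
Reagents that add atoms: potassium tert-butoxide, CC(C)(C)[O-].[K+]
Why: In this dichlorovinyl ether route to ynol ethers, tert-butoxide generates dichloroacetylene from trichloroethylene and adds to it, and two equivalents of butyllithium then effect deprotonation/β-elimination and chlorine–lithium exchange to the lithium acetylide, which water protonates.

Step 11
Reactants: 14 methyl (3R,5E)-3-[3,4-bis(benzyloxy)phenyl]-6-(chlorocarbonyl)-8-(3,4-dimethoxyphenyl)oct-5-enoate; 18 tert-butoxyacetylene (4 equiv)
Product: 24 (R)-4-[3,4-bis(benzyloxy)phenyl]-7-tert-butoxy-6-[2-(3,4-dimethoxyphenyl)ethyl]chroman-2-one, via vinylketene 19 (not isolated), via vinylcyclobutenone 20 (not isolated), via dienylketene 21 (not isolated), via cyclohexadienone 22 (not isolated), via phenol ester 23 (not isolated)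
Conditions: Et3N (2.5 equiv), CH2Cl2, 0 → 35 °C, slow addition of 14; volatiles off at ≤ 25 °C; then toluene, 4 Å MS, 90 °C
Reagents that add atoms: none
Why: Proposed new method: Triethylamine removes a γ-hydrogen (the C4 methylene of 14, the only acidic set) with loss of chloride to give vinylketene 19; the unsubstituted, nucleophilic carbon of 18 attacks the ketene carbon in a [2+2] cycloaddition to 3-tert-butoxy-4-vinylcyclobutenone 20, and on heating strain-driven 4π opening to dienylketene 21, 6π electrocyclisation to dienone 22 and tautomerisation give phenol 23, which lactonises to 24. The closest known reaction type is the Danheiser benzannulation of vinylketenes with alkoxy- or siloxyalkynes, where the vinylketene comes from a cyclobutenone or a photochemical Wolff rearrangement; making it by 1,4-dehydrochlorination beside the ynol ether has precedent only in the separate [2+2] reactions of amine-generated ketenes with alkoxyacetylenes. Ring A closes by thermal 6π electrocyclisation (C8a–C4a) after the cycloaddition has laid down C8a–C8 and C7–C6, and ring B closes by 6-exo-trig acyl substitution of the C8a phenol on the methyl ester (O1–C2), pulled forward by sequestering methanol on the sieves. No stereocentre is created: C4 is at most allylic in the intermediates, is not deprotonated by a tertiary amine and keeps its configuration. The selectivity needed is regiochemical (OtBu on C7 beside C6, H on C8) and is fixed by the polarity match between the electrophilic ketene carbon and the β-carbon of the ynol ether, while reversible cyclobutenone opening feeds whichever dienylketene geometry can cyclise. Because tert-butyl ynol ethers shed isobutene on warming, the cycloaddition is kept at or below 35 °C and the mixture is heated only after excess 18 has been evaporated; the alkene geometry of 14 is immaterial since it is erased in 19.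

Step 12
Reactants: 24 (R)-4-[3,4-bis(benzyloxy)phenyl]-7-tert-butoxy-6-[2-(3,4-dimethoxyphenyl)ethyl]chroman-2-one
Product: 25 (R)-4-[3,4-bis(benzyloxy)phenyl]-6-[2-(3,4-dimethoxyphenyl)ethyl]-7-hydroxychroman-2-one
Conditions: TFA/CH2Cl2 (1:3), Et3SiH (3 equiv), 0 °C
Reagents that add atoms: none
Why: The aryl tert-butyl ether ionises readily in TFA with the cation reduced to isobutane by the silane, while benzyl and methyl aryl ethers and the lactone survive, and any open-chain 23 carried over should lactonise under the same acid.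

Step 13
Reactants: 25 (R)-4-[3,4-bis(benzyloxy)phenyl]-6-[2-(3,4-dimethoxyphenyl)ethyl]-7-hydroxychroman-2-one
Product: 26 (R)-4-(3,4-dihydroxyphenyl)-6-[2-(3,4-dimethoxyphenyl)ethyl]-7-hydroxychroman-2-one (CNP0376539.1)
Conditions: H2 (1 atm), 10% Pd/C, EtOAc, 20 °C; inert work-up
Reagents that add atoms: none
Why: Palladium-catalysed hydrogenolysis cleaves the two benzylic C–O bonds, while the aryl-ester lactone, the C–C-bonded diarylmethine C4 and the methyl ethers are inert in a non-nucleophilic solvent.

Compound list
1 | 3,4-bis(benzyloxy)benzaldehyde | O=Cc1ccc(OCc2ccccc2)c(OCc2ccccc2)c1 | starting material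
2 | ethyl acetoacetate | CCOC(=O)CC(C)=O | starting material
3 | diethyl 2,4-diacetyl-3-[3,4-bis(benzyloxy)phenyl]pentanedioate (diastereomer mixture; may sit as its cyclic aldol form) | CCOC(=O)C(C(C)=O)C(c1ccc(OCc2ccccc2)c(OCc2ccccc2)c1)C(C(C)=O)C(=O)OCC | intermediate
4 | 3-[3,4-bis(benzyloxy)phenyl]pentanedioic acid | OC(=O)CC(CC(=O)O)c1ccc(OCc2ccccc2)c(OCc2ccccc2)c1 | intermediate
5 | 4-[3,4-bis(benzyloxy)phenyl]oxane-2,6-dione | O=C1CC(CC(=O)O1)c1ccc(OCc2ccccc2)c(OCc2ccccc2)c1 | intermediate
6 | (R)-3-[3,4-bis(benzyloxy)phenyl]-5-methoxy-5-oxopentanoic acid | OC(=O)C[C@H](CC(=O)OC)c1ccc(OCc2ccccc2)c(OCc2ccccc2)c1 | intermediate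
7 | methyl (R)-3-[3,4-bis(benzyloxy)phenyl]-5-hydroxypentanoate | OCC[C@H](CC(=O)OC)c1ccc(OCc2ccccc2)c(OCc2ccccc2)c1 | intermediate
8 | methyl (R)-3-[3,4-bis(benzyloxy)phenyl]-5-oxopentanoate | O=CC[C@H](CC(=O)OC)c1ccc(OCc2ccccc2)c(OCc2ccccc2)c1 | intermediate
9 | tert-butyl diethylphosphonoacetate | CCOP(=O)(OCC)CC(=O)OC(C)(C)C | starting material
10 | 4-(2-bromoethyl)-1,2-dimethoxybenzene | COc1ccc(CCBr)cc1OC | starting material
11 | tert-butyl 2-(diethoxyphosphoryl)-4-(3,4-dimethoxyphenyl)butanoate (racemic) | CCOP(=O)(OCC)C(CCc1ccc(OC)c(OC)c1)C(=O)OC(C)(C)C | intermediate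
12 | methyl (3R,5E)-3-[3,4-bis(benzyloxy)phenyl]-6-(tert-butoxycarbonyl)-8-(3,4-dimethoxyphenyl)oct-5-enoate | COc1ccc(CC/C(C(=O)OC(C)(C)C)=C\C[C@H](CC(=O)OC)c2ccc(OCc3ccccc3)c(OCc3ccccc3)c2)cc1OC | intermediate
13 | (2E,5R)-5-[3,4-bis(benzyloxy)phenyl]-2-[2-(3,4-dimethoxyphenyl)ethyl]-7-methoxy-7-oxohept-2-enoic acid | COc1ccc(CC/C(C(=O)O)=C\C[C@H](CC(=O)OC)c2ccc(OCc3ccccc3)c(OCc3ccccc3)c2)cc1OC | intermediate
14 | methyl (3R,5E)-3-[3,4-bis(benzyloxy)phenyl]-6-(chlorocarbonyl)-8-(3,4-dimethoxyphenyl)oct-5-enoate | COc1ccc(CC/C(C(=O)Cl)=C\C[C@H](CC(=O)OC)c2ccc(OCc3ccccc3)c(OCc3ccccc3)c2)cc1OC | intermediate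
15 | trichloroethylene | ClC=C(Cl)Cl | starting material
16 | (E)-1-tert-butoxy-1,2-dichloroethene | CC(C)(C)O/C(Cl)=C\Cl | intermediate
17 | lithium tert-butoxyacetylide | [Li]C#COC(C)(C)C | intermediate
18 | tert-butoxyacetylene | C#COC(C)(C)C | intermediate
19 | methyl (3S,4E)-3-[3,4-bis(benzyloxy)phenyl]-6-[2-(3,4-dimethoxyphenyl)ethyl]-7-oxohepta-4,6-dienoate (vinylketene) | COc1ccc(CCC(=C=O)/C=C/[C@H](CC(=O)OC)c2ccc(OCc3ccccc3)c(OCc3ccccc3)c2)cc1OC | intermediate
20 | methyl (3S,4E)-3-[3,4-bis(benzyloxy)phenyl]-5-{2-tert-butoxy-1-[2-(3,4-dimethoxyphenyl)ethyl]-4-oxocyclobut-2-en-1-yl}pent-4-enoate (both epimers at the ring carbon) | COc1ccc(CCC2(/C=C/[C@H](CC(=O)OC)c3ccc(OCc4ccccc4)c(OCc4ccccc4)c3)C(=O)C=C2OC(C)(C)C)cc1OC | intermediate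
21 | methyl (3S,4E,6E)-3-[3,4-bis(benzyloxy)phenyl]-7-tert-butoxy-6-[2-(3,4-dimethoxyphenyl)ethyl]-9-oxonona-4,6,8-trienoate (dienylketene, ketene arm cis to the dienyl arm) | O=C=C/C(OC(C)(C)C)=C(\C=C\[C@H](CC(=O)OC)c1ccc(OCc2ccccc2)c(OCc2ccccc2)c1)CCc1ccc(OC)c(OC)c1 | intermediate
22 | methyl (3S)-3-[3,4-bis(benzyloxy)phenyl]-3-{4-tert-butoxy-5-[2-(3,4-dimethoxyphenyl)ethyl]-2-oxocyclohexa-3,5-dien-1-yl}propanoate (both epimers at ring C1) | O=C1C=C(OC(C)(C)C)C(CCc2ccc(OC)c(OC)c2)=CC1[C@H](CC(=O)OC)c1ccc(OCc2ccccc2)c(OCc2ccccc2)c1 | intermediate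
23 | methyl (3R)-3-[3,4-bis(benzyloxy)phenyl]-3-{4-tert-butoxy-5-[2-(3,4-dimethoxyphenyl)ethyl]-2-hydroxyphenyl}propanoate | Oc1cc(OC(C)(C)C)c(CCc2ccc(OC)c(OC)c2)cc1[C@H](CC(=O)OC)c1ccc(OCc2ccccc2)c(OCc2ccccc2)c1 | intermediate
24 | (R)-4-[3,4-bis(benzyloxy)phenyl]-7-tert-butoxy-6-[2-(3,4-dimethoxyphenyl)ethyl]chroman-2-one | COc1ccc(CCc2cc3c(cc2OC(C)(C)C)OC(=O)C[C@@H]3c2ccc(OCc3ccccc3)c(OCc3ccccc3)c2)cc1OC | intermediate
25 | (R)-4-[3,4-bis(benzyloxy)phenyl]-6-[2-(3,4-dimethoxyphenyl)ethyl]-7-hydroxychroman-2-one | COc1ccc(CCc2cc3c(cc2O)OC(=O)C[C@@H]3c2ccc(OCc3ccccc3)c(OCc3ccccc3)c2)cc1OC | intermediate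
26 | (R)-4-(3,4-dihydroxyphenyl)-6-[2-(3,4-dimethoxyphenyl)ethyl]-7-hydroxychroman-2-one | COc1ccc(CCc2cc3c(cc2O)OC(=O)C[C@@H]3c2ccc(O)c(O)c2)cc1OC | target

Total step count: 13 (steps 6 and 10 are side branches). Longest linear sequence: 11 steps (1–5, 7–9, 11–13).

Steps most likely to fail

Step 11. The vinylketene may dimerise or be consumed by the amine and its hydrochloride faster than the ynol ether captures it. The ynol ether may fragment by retro-ene loss of isobutene before it reacts. Ring opening of the cyclobutenone may stall, or released methanol may trap the dienylketene before 6π closure. Lactonisation may stop at the open hydroxy ester. The fallback uses only known chemistry, takes ring A from the aromatic pool and sets C4 by Rh-catalysed asymmetric conjugate arylation of a coumarin (Hayashi–Miyaura type). It sets out from bromide 10 and comes back to the route at the target 26. Purchased 5-bromo-2,4-dihydroxybenzaldehyde is benzylated at the non-chelated 4-hydroxyl (BnBr, KHCO3, MeCN) to give 4-(benzyloxy)-5-bromo-2-hydroxybenzaldehyde F1. Wittig olefination with ethyl (triphenylphosphoranylidene)acetate in hot N,N-diethylaniline, with lactonisation in the same operation, should give 7-(benzyloxy)-6-bromo-2H-chromen-2-one F2. Bromide 10 is converted with activated zinc and LiCl in THF into [2-(3,4-dimethoxyphenyl)ethyl]zinc bromide F3. Negishi coupling of F3 with F2 (Pd(OAc)2/SPhos, THF) should give 7-(benzyloxy)-6-[2-(3,4-dimethoxyphenyl)ethyl]-2H-chromen-2-one F4. 1,4-Addition of purchased 3,4-bis(benzyloxy)phenylboronic acid under Rh(acac)(C2H4)2/(R)-SEGPHOS in dioxane/water at 60 °C should give (R)-7-(benzyloxy)-4-[3,4-bis(benzyloxy)phenyl]-6-[2-(3,4-dimethoxyphenyl)ethyl]chroman-2-one F5. The ligand antipode is chosen so that C4 is R. Hydrogenolysis under the conditions of step 13 then removes all three benzyl groups and gives 26.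

Step 3. Discrimination between the two enantiotopic carbonyl groups may be poor, through uncatalysed background methanolysis or catalyst self-association, or induction may run in the opposite sense. The fallback replaces asymmetric catalysis by classical resolution; it sets out from anhydride 5 and comes back at 6. Anhydride 5 is opened unselectively in refluxing methanol to racemic 3-[3,4-bis(benzyloxy)phenyl]-5-methoxy-5-oxopentanoic acid F6. Its salt with 1-phenylethylamine (one antipode, whichever gives the less soluble salt of the R acid) is recrystallised to constant rotation to give 1-phenylethylammonium (R)-3-[3,4-bis(benzyloxy)phenyl]-5-methoxy-5-oxopentanoate F7. Acidification releases 6. The acid left in the mother liquor is saponified back to the achiral diacid 4 and recycled.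

Step 4. The 5-hydroxy ester may cyclise onto its own methyl ester during quench or chromatography, giving the δ-lactone with loss of methanol, and excess borane may begin to reduce the ester. The fallback never passes through the alcohol oxidation level; it sets out from 6 and comes back at 8. Acid 6 is coupled with ethanethiol (EDC, DMAP, CH2Cl2) to give methyl (S)-3-[3,4-bis(benzyloxy)phenyl]-5-(ethylsulfanyl)-5-oxopentanoate F8, which has the same spatial arrangement and changes descriptor only by CIP ranking. Fukuyama reduction (Et3SiH, Pd/C, acetone, 20 °C) should take F8 directly to aldehyde 8, the aprotic solvent keeping the benzyl ethers out of reach of the catalyst.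

Further compounds
F1 | step 11 | 4-(benzyloxy)-5-bromo-2-hydroxybenzaldehyde | O=Cc1cc(Br)c(OCc2ccccc2)cc1O
F2 | step 11 | 7-(benzyloxy)-6-bromo-2H-chromen-2-one | O=c1ccc2cc(Br)c(OCc3ccccc3)cc2o1
F3 | step 11 | [2-(3,4-dimethoxyphenyl)ethyl]zinc bromide | COc1ccc(CC[Zn]Br)cc1OC
F4 | step 11 | 7-(benzyloxy)-6-[2-(3,4-dimethoxyphenyl)ethyl]-2H-chromen-2-one | COc1ccc(CCc2cc3ccc(=O)oc3cc2OCc2ccccc2)cc1OC
F5 | step 11 | (R)-7-(benzyloxy)-4-[3,4-bis(benzyloxy)phenyl]-6-[2-(3,4-dimethoxyphenyl)ethyl]chroman-2-one | COc1ccc(CCc2cc3c(cc2OCc2ccccc2)OC(=O)C[C@@H]3c2ccc(OCc3ccccc3)c(OCc3ccccc3)c2)cc1OC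
F6 | step 3 | rac-3-[3,4-bis(benzyloxy)phenyl]-5-methoxy-5-oxopentanoic acid | OC(=O)CC(CC(=O)OC)c1ccc(OCc2ccccc2)c(OCc2ccccc2)c1
F7 | step 3 | 1-phenylethylammonium (R)-3-[3,4-bis(benzyloxy)phenyl]-5-methoxy-5-oxopentanoate (the SMILES omits the configuration of the amine) | [O-]C(=O)C[C@H](CC(=O)OC)c1ccc(OCc2ccccc2)c(OCc2ccccc2)c1.CC([NH3+])c1ccccc1
F8 | step 4 | methyl (S)-3-[3,4-bis(benzyloxy)phenyl]-5-(ethylsulfanyl)-5-oxopentanoate | CCSC(=O)C[C@H](CC(=O)OC)c1ccc(OCc2ccccc2)c(OCc2ccccc2)c1
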